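All runs stem from a simulated flask on assumed constants; scatter was added.

Ask which flask ends with the longer chains, Tuesday's or Thursday's. Z is the monomer, J starts chains, G is Z built into chains, and L is a further species.

in all of them: L 0.198 M; J 1.5 mM
- north-west: Z 0.75 M; run made earlier
- north: Z 1.1 M; run made earlier
- south-east: Z 1.9 M; run made earlier
- Tuesday's: Z 0.66 M; time 30 h
- Thursday's: Z 2.0 M; time 30 h

| run | time / h | G / % | Z / % |
|---|---|---|---|
| north-west | 1.50 | 37 | 38 |
| north-west | 3.00 | 38 | 40 |
| north-west | 6.00 | 35 | 38 |
| north-west | 12.0 | 36 | 40 |
| north-west | 20.0 | 36 | 41 |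
| north | 4.00 | 57 | 26 |
| north | 8.00 | 54 | 25 |
| north | 12.0 | 57 | 25 |
| north | 15.0 | 57 | 24 |
| north | 20.0 | 56 | 25 |
| south-east | 1.50 | 71 | 20 |
| south-east | 3.00 | 71 | 15 |
| south-east | 6.00 | 73 | 15 |
| south-east | 12.0 | 74 | 15 |
| south-east | 20.0 | 74 | 14 |

(each reading ± 1.5 percentage points)

1. which of the two ends with the longer chains by the average number of monomer units in a chain (chains begun, living or dead) ("neither" if they lie within 10%) (Tuesday's / Thursday's / neither)
2. average number of monomer units in a chain (chains begun, living or dead) at the end, Tuesday's
3. average number of monomer units in a chain (chains begun, living or dead) at the end, Thursday's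

- the average divides the monomer in chains by the number of chains begun, living and dead together
- the numbers in the tables scatter by 1.5 percentage points (one standard deviation)
- the earlier runs do not show the number of chains; that part of a forecast is a guess

Climb the time scales from the fastest. At the first north-west reading, 1.50 h, Z already stands at 38% of its charge. The south-east run reads Z 20% at 1.50 h and 15% at 3.00 h. On the next rung the readings stay flat: south-east Z is 14% at 20.0 h, with a scatter of 1.5 percentage points. The last rung is the asked 30 h, past the readings, so reckon an end state.

Free Z at the last readings is 0.307 M, 0.275 M and 0.266 M, for charges from 0.75 M to 1.9 M. Their mean is 0.283 M. Call it the floor: the free Z read at the end of these runs, a reading of the equilibrium monomer concentration.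

First round: put the Z above the floor into G. With one chain per J, which is a guess, Tuesday's gets 251 units. Test this on the north run. It promises 0.817 M of G, but the last reading shows 0.616 M. Across the runs, G and Z together fall short of the charge by 0.203 M on average, beside 0.198 M of L.

So go round again and take one Z per L. The length is (c_Z − floor − c_L)/c_J. Tuesday's gets 119 and Thursday's 1010, so Thursday's chains are longer.

The forecast names Thursday's, with 118 and 1005 beside my 119 and 1010, on the ground “This looks like a polymerisation equilibrium”.

The flask gives Thursday's: 113 on Tuesday's and 1010 on Thursday's.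

    Z + J → E + G (k = 26.0 M⁻¹ h⁻¹)
    Z + E → G + E, rate k2*[E]*[Z] (k = 1200 M⁻¹ h⁻¹)
    E + Z → D (k = 0.0870 M⁻¹ h⁻¹)
    L + Z → Q (k = 3.30 M⁻¹ h⁻¹)
    G + E → Z + E, rate k5*[E] as long as [G] is above zero (k = 350 h⁻¹)

Now cut L to 0.050 M and hold the rest of Tuesday's recipe. Reckon this neighbour the same way: 218 units. The neighbour gives 212, twice Tuesday's length. Its free Z ends at 44% of the charge, as in Tuesday's. Its G ends at 48.1% of the Z charged, against 25.7% in Tuesday's.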